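## Retrosynthetic overview

1. Target 20 ⇐ 19 (demethylation of the methoxy ortho to the ester) ⇐ 18 by closing the pyran C3–O bond (enantioselective Wacker-type etherification, sets C3).
2. 18 ⇐ 16 (α-iodination, Stille hydroxymethylation) ⇐ 15 (dehydrogenation) ⇐ 13 by one-carbon ring expansion (diazoalkane homologation, a 1,2-shift): the alkylated α-carbon of the cyclopentanone becomes the β-carbon (C4a) of the cyclohexenone.
3. 13 ⇐ 10 + (E)-1-bromopent-2-ene; 10 ⇐ 8 by desymmetrising CBS reduction (sets C6 and C7) and acetylation.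
4. 8 ⇐ 2-methylcyclopentane-1,3-dione + acid 5 (oxidative α-acyloxylation); 5 ⇐ two units of methyl acetoacetate via methyl orsellinate.
5. Ring order: arene (step 1); carbocycle bought five-membered and expanded to six (step 8); pyran last (step 12).

Assumption: 13–15 are carried as C4-epimer mixtures (that centre is erased in step 9), and the ligand antipode that gives 3S in step 12 is to be established by a model cyclisation.

## Route

Step 1
Reactants: 1 methyl acetoacetate (2 equiv)
Product: 3 methyl orsellinate, via methyl 3,5,7-trioxooctanoate 2 (not isolated)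
Conditions: NaH, THF, 0 °C; n-BuLi, −78 °C → reflux; then 1 M HCl
Reagents that add atoms: none
Why: Claisen self-condensation of the acetoacetate dianion gives triketo ester 2, which closes by intramolecular aldol condensation and aromatises (biomimetic tetraketide cyclisation); no stereocentre.

Step 2
Reactants: 3 methyl orsellinate
Product: 4 methyl 2,4-dimethoxy-6-methylbenzoate
Conditions: MeI (5 equiv), K2CO3, DMF, 60 °C
Reagents that add atoms: iodomethane, CI
Why: Williamson O-methylation under forcing conditions also alkylates the hydrogen-bonded 2-OH, masking the phenol against the oxidants and iodine used later.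

Step 3
Reactants: 4 methyl 2,4-dimethoxy-6-methylbenzoate
Product: 5 2,4-dimethoxy-6-methylbenzoic acid
Conditions: KOH, DMSO–H2O, 100 °C; then HCl
Reagents that add atoms: potassium hydroxide, [K+].[OH-]
Why: Saponification of the hindered benzoate is forced in hot aqueous DMSO, and the electron-rich acid does not decarboxylate under base.

Step 4
Reactants: 5 2,4-dimethoxy-6-methylbenzoic acid; 6 2-methylcyclopentane-1,3-dione
Product: 8 1-methyl-2,5-dioxocyclopentyl 2,4-dimethoxy-6-methylbenzoate, via bis(aroyloxy)iodobenzene 7 (not isolated)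
Conditions: PhI(OAc)2, 5 (2.1 equiv), PhCl, 50 °C, 20 mbar; then 6, MeCN, 25 °C
Reagents that add atoms: none
Why: Ligand exchange gives the trivalent iodine dicarboxylate 7, and its reaction with the dione enol followed by reductive C–O ligand coupling (α-acyloxylation of a 1,3-dicarbonyl compound) builds the hindered tertiary ester on an achiral substrate, so no tertiary alcohol has to be acylated.

Step 5
Reactants: 8 1-methyl-2,5-dioxocyclopentyl 2,4-dimethoxy-6-methylbenzoate
Product: 9 (1S,2S)-2-hydroxy-1-methyl-5-oxocyclopentyl 2,4-dimethoxy-6-methylbenzoate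
Conditions: (R)-Me-CBS oxazaborolidine (10 mol %), BH3·SMe2 (0.6 equiv), THF, −40 °C; then MeOH
Reagents that add atoms: none
Why: Corey–Bakshi–Shibata reduction desymmetrises the prochiral dione: the catalyst binds the carbonyl lone pair anti to the quaternary carbon and hydride arrives anti to the bulky aroyloxy group, giving the (S)-carbinol cis to the ester oxygen and setting both C6 and C7 of the target.

Step 6
Reactants: 9 (1S,2S)-2-hydroxy-1-methyl-5-oxocyclopentyl 2,4-dimethoxy-6-methylbenzoate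
Product: 10 (1S,2S)-2-acetoxy-1-methyl-5-oxocyclopentyl 2,4-dimethoxy-6-methylbenzoate
Conditions: Ac2O, pyridine, DMAP (cat.), CH2Cl2, 0 → 25 °C
Reagents that add atoms: acetic anhydride, CC(=O)OC(C)=O
Why: DMAP-catalysed acetylation of the secondary alcohol; the doubly ortho-substituted aryl ester is too hindered to migrate.

Step 7
Reactants: 10 (1S,2S)-2-acetoxy-1-methyl-5-oxocyclopentyl 2,4-dimethoxy-6-methylbenzoate; 11 (E)-1-bromopent-2-ene
Product: 13 (1S,2S)-2-acetoxy-1-methyl-5-oxo-4-[(E)-pent-2-en-1-yl]cyclopentyl 2,4-dimethoxy-6-methylbenzoate (C4 epimers), via lithium enolate 12 (not isolated)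
Conditions: LiN(SiMe3)2, THF, −78 °C; 11, DMPU, −78 → −40 °C
Reagents that add atoms: none
Why: Kinetic enolate alkylation (SN2 at the primary allylic bromide) can occur only at the single enolisable α-carbon, the future C4a; the new stereocentre is immaterial because it becomes sp2 in step 9.

Step 8
Reactants: 13 (1S,2S)-2-acetoxy-1-methyl-5-oxo-4-[(E)-pent-2-en-1-yl]cyclopentyl 2,4-dimethoxy-6-methylbenzoate
Product: 15 (1S,2S)-2-acetoxy-1-methyl-6-oxo-4-[(E)-pent-2-en-1-yl]cyclohexyl 2,4-dimethoxy-6-methylbenzoate (C4 epimers), via α-trimethylsilyl ketone 14 (not isolated)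
Conditions: TMSCHN2, Sc(OTf)3 (10 mol %), CH2Cl2, −78 → 0 °C; then 1 M HCl, THF
Reagents that add atoms: (trimethylsilyl)diazomethane, C[Si](C)(C)C=[N+]=[N-]
Why: Lewis acid-catalysed diazoalkane–ketone homologation (Tiffeneau–Demjanov-type 1,2-shift): TMSCHN2 adds to the activated carbonyl and the bond to the tertiary alkylated carbon migrates with retention as N2 leaves (the electron-poor quaternary acyloxy carbon migrates poorly), so the ring grows to six and the alkylated α-carbon becomes the β-carbon while C6 and C7 are untouched.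

Step 9
Reactants: 15 (1S,2S)-2-acetoxy-1-methyl-6-oxo-4-[(E)-pent-2-en-1-yl]cyclohexyl 2,4-dimethoxy-6-methylbenzoate
Product: 16 (1S,6S)-6-acetoxy-1-methyl-2-oxo-4-[(E)-pent-2-en-1-yl]cyclohex-3-en-1-yl 2,4-dimethoxy-6-methylbenzoate
Conditions: IBX, 4-methoxypyridine N-oxide, DMSO, 25 °C
Reagents that add atoms: none
Why: IBX α,β-dehydrogenation through the only possible enol (toward the new CH2) gives a single enone regioisomer and erases the C4 epimer mixture.

Step 10
Reactants: 16 (1S,6S)-6-acetoxy-1-methyl-2-oxo-4-[(E)-pent-2-en-1-yl]cyclohex-3-en-1-yl 2,4-dimethoxy-6-methylbenzoate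
Product: 17 (1S,6S)-6-acetoxy-3-iodo-1-methyl-2-oxo-4-[(E)-pent-2-en-1-yl]cyclohex-3-en-1-yl 2,4-dimethoxy-6-methylbenzoate
Conditions: I2, pyridine, DMAP (cat.), CH2Cl2, 25 °C
Reagents that add atoms: iodine, II
Why: Johnson α-iodination of the enone (amine-mediated addition–iodination–elimination) puts the coupling handle on C8a without touching the isolated alkene or the methylated arene.

Step 11
Reactants: 17 (1S,6S)-6-acetoxy-3-iodo-1-methyl-2-oxo-4-[(E)-pent-2-en-1-yl]cyclohex-3-en-1-yl 2,4-dimethoxy-6-methylbenzoate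
Product: 18 (1S,6S)-6-acetoxy-3-(hydroxymethyl)-1-methyl-2-oxo-4-[(E)-pent-2-en-1-yl]cyclohex-3-en-1-yl 2,4-dimethoxy-6-methylbenzoate
Conditions: Bu3SnCH2OH, Pd(PPh3)4 (5 mol %), dioxane, 90 °C
Reagents that add atoms: (tributylstannyl)methanol, CCCC[Sn](CCCC)(CCCC)CO
Why: Stille (Kosugi) cross-coupling of the vinyl iodide with the hydroxymethylstannane delivers C1 together with its oxygen.

Step 12
Reactants: 18 (1S,6S)-6-acetoxy-3-(hydroxymethyl)-1-methyl-2-oxo-4-[(E)-pent-2-en-1-yl]cyclohex-3-en-1-yl 2,4-dimethoxy-6-methylbenzoate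
Product: 19 (3S,6S,7S)-6-acetoxy-7-methyl-8-oxo-3-[(E)-prop-1-en-1-yl]-3,4,5,6,7,8-hexahydro-1H-isochromen-7-yl 2,4-dimethoxy-6-methylbenzoate
Conditions: Pd(OCOCF3)2 (10 mol %), i-Pr-SPRIX (12 mol %, enantiomer giving the (3S)-ether), p-benzoquinone (2 equiv), CH2Cl2, 0 °C
Reagents that add atoms: none
Why: Proposed new method: enantioselective 6-exo Wacker-type oxidative etherification in which a cationic divalent palladium–SPRIX complex activates the (E)-alkene, the primary allylic alcohol adds to the proximal alkene carbon (catalyst-controlled face selection sets C3 as S, the remote C6/C7 centres giving no bias), β-hydride elimination away from oxygen releases the (E)-propenyl group and zerovalent palladium is reoxidised by benzoquinone; closest known reaction type: asymmetric Wacker-type cyclisations of alkenyl alcohols and 2-allylphenols with Pd–SPRIX or Pd–boxax catalysts and racemic oxidative cyclisations of 2-(2-alkenyl)benzyl alcohols to 3-vinylisochromans, not yet shown for a 6-exo closure onto a 1,2-dialkyl alkene with catalyst-controlled diastereoselection.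

Step 13
Reactants: 19 (3S,6S,7S)-6-acetoxy-7-methyl-8-oxo-3-[(E)-prop-1-en-1-yl]-3,4,5,6,7,8-hexahydro-1H-isochromen-7-yl 2,4-dimethoxy-6-methylbenzoate
Product: 20 (3S,6S,7S)-6-acetoxy-7-methyl-8-oxo-3-[(E)-prop-1-en-1-yl]-3,4,5,6,7,8-hexahydro-1H-isochromen-7-yl 2-hydroxy-4-methoxy-6-methylbenzoate (target)
Conditions: BCl3, CH2Cl2, −78 °C; then H2O
Reagents that add atoms: none
Why: BCl3 chelated between the ester carbonyl and the ortho methoxy group cleaves only that methyl ether (chelation-controlled Lewis acid demethylation), leaving the para methoxy group, the acetate, the allylic ether and all stereocentres untouched at −78 °C.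

## Compound list

1 | methyl acetoacetate | CC(=O)CC(=O)OC | starting material
2 | methyl 3,5,7-trioxooctanoate (not isolated) | COC(=O)CC(=O)CC(=O)CC(C)=O | intermediate
3 | methyl orsellinate (methyl 2,4-dihydroxy-6-methylbenzoate) | COC(=O)c1c(C)cc(O)cc1O | intermediate
4 | methyl 2,4-dimethoxy-6-methylbenzoate | COC(=O)c1c(C)cc(OC)cc1OC | intermediate
5 | 2,4-dimethoxy-6-methylbenzoic acid | OC(=O)c1c(C)cc(OC)cc1OC | intermediate
6 | 2-methylcyclopentane-1,3-dione | CC1C(=O)CCC1=O | starting material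
7 | [bis(2,4-dimethoxy-6-methylbenzoyloxy)iodo]benzene (not isolated) | COc1cc(C)c(C(=O)OI(OC(=O)c2c(C)cc(OC)cc2OC)c2ccccc2)c(OC)c1 | intermediate
8 | 1-methyl-2,5-dioxocyclopentyl 2,4-dimethoxy-6-methylbenzoate | CC1(OC(=O)c2c(C)cc(OC)cc2OC)C(=O)CCC1=O | intermediate
9 | (1S,2S)-2-hydroxy-1-methyl-5-oxocyclopentyl 2,4-dimethoxy-6-methylbenzoate | O=C1[C@@](C)(OC(=O)c2c(C)cc(OC)cc2OC)[C@@H](O)CC1 | intermediate
10 | (1S,2S)-2-acetoxy-1-methyl-5-oxocyclopentyl 2,4-dimethoxy-6-methylbenzoate | O=C1[C@@](C)(OC(=O)c2c(C)cc(OC)cc2OC)[C@@H](OC(C)=O)CC1 | intermediate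
11 | (E)-1-bromopent-2-ene | CC/C=C/CBr | starting material
12 | lithium enolate of 10 (not isolated) | [Li]OC=1[C@@](C)(OC(=O)c2c(C)cc(OC)cc2OC)[C@@H](OC(C)=O)CC=1 | intermediate
13 | (1S,2S)-2-acetoxy-1-methyl-5-oxo-4-[(E)-pent-2-en-1-yl]cyclopentyl 2,4-dimethoxy-6-methylbenzoate (C4 epimers) | O=C1[C@@](C)(OC(=O)c2c(C)cc(OC)cc2OC)[C@@H](OC(C)=O)CC1C/C=C/CC | intermediate
14 | (1S,2S)-2-acetoxy-1-methyl-6-oxo-4-[(E)-pent-2-en-1-yl]-5-(trimethylsilyl)cyclohexyl 2,4-dimethoxy-6-methylbenzoate (not isolated) | O=C1[C@@](C)(OC(=O)c2c(C)cc(OC)cc2OC)[C@@H](OC(C)=O)CC(C/C=C/CC)C1[Si](C)(C)C | intermediate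
15 | (1S,2S)-2-acetoxy-1-methyl-6-oxo-4-[(E)-pent-2-en-1-yl]cyclohexyl 2,4-dimethoxy-6-methylbenzoate (C4 epimers) | O=C1[C@@](C)(OC(=O)c2c(C)cc(OC)cc2OC)[C@@H](OC(C)=O)CC(C/C=C/CC)C1 | intermediate
16 | (1S,6S)-6-acetoxy-1-methyl-2-oxo-4-[(E)-pent-2-en-1-yl]cyclohex-3-en-1-yl 2,4-dimethoxy-6-methylbenzoate | O=C1[C@@](C)(OC(=O)c2c(C)cc(OC)cc2OC)[C@@H](OC(C)=O)CC(C/C=C/CC)=C1 | intermediate
17 | (1S,6S)-6-acetoxy-3-iodo-1-methyl-2-oxo-4-[(E)-pent-2-en-1-yl]cyclohex-3-en-1-yl 2,4-dimethoxy-6-methylbenzoate | O=C1[C@@](C)(OC(=O)c2c(C)cc(OC)cc2OC)[C@@H](OC(C)=O)CC(C/C=C/CC)=C1I | intermediate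
18 | (1S,6S)-6-acetoxy-3-(hydroxymethyl)-1-methyl-2-oxo-4-[(E)-pent-2-en-1-yl]cyclohex-3-en-1-yl 2,4-dimethoxy-6-methylbenzoate | O=C1[C@@](C)(OC(=O)c2c(C)cc(OC)cc2OC)[C@@H](OC(C)=O)CC(C/C=C/CC)=C1CO | intermediate
19 | (3S,6S,7S)-6-acetoxy-7-methyl-8-oxo-3-[(E)-prop-1-en-1-yl]-3,4,5,6,7,8-hexahydro-1H-isochromen-7-yl 2,4-dimethoxy-6-methylbenzoate | C/C=C/[C@@H]1CC2=C(CO1)C(=O)[C@@](C)(OC(=O)c1c(C)cc(OC)cc1OC)[C@@H](OC(C)=O)C2 | intermediate
20 | (3S,6S,7S)-6-acetoxy-7-methyl-8-oxo-3-[(E)-prop-1-en-1-yl]-3,4,5,6,7,8-hexahydro-1H-isochromen-7-yl 2-hydroxy-4-methoxy-6-methylbenzoate | C/C=C/[C@@H]1CC2=C(CO1)C(=O)[C@@](C)(OC(=O)c1c(C)cc(OC)cc1O)[C@@H](OC(C)=O)C2 | target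

## Step count and risks

Total step count: 13. Longest linear sequence: 13 (steps 1–13; acid 5 is joined to dione 6 at the outset, so the route is linear).

Three steps most likely to fail:

Step 4. The oxidative C–O coupling must build a fully substituted carbon with a doubly ortho-substituted carboxylate, and acetate transfer or over-oxidation could compete. The fallback sets out from 6, which is hydroxylated with dimethyldioxirane (acetone, 0 °C) to 2-hydroxy-2-methylcyclopentane-1,3-dione F1. Acid 5 is converted with (COCl)2 and catalytic DMF into 2,4-dimethoxy-6-methylbenzoyl chloride F2. F1 is then acylated with F2 (Et3N, DMAP, CH2Cl2, 40 °C), a classical nucleophilic acylation of a tertiary alcohol, and the route is rejoined at 8.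

Step 8. The ketone of 13 lies between a quaternary and a tertiary carbon, so addition of TMSCHN2 may be slow and oxirane formation can compete. The fallback sets out from 13, which is converted with TMSOTf and Et3N into the trimethylsilyl enol ether F3 (only one regioisomer is possible). Cyclopropanation with Et2Zn and CH2I2 gives the siloxycyclopropane F4. FeCl3 in DMF opens the internal cyclopropane bond by one-electron oxidation and β-scission to the ring-expanded β-chloro ketone F5, and NaOAc in MeOH eliminates HCl. This Saegusa–Ito ring expansion rejoins the route directly at enone 16, so 15 and step 9 are bypassed.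

Step 12 (the new step). Oxidation of the primary allylic alcohol by palladium, alkene isomerisation or poor face selection could defeat it. The fallback uses known chemistry and sets out from 18. Phenylselenoetherification with N-(phenylseleno)phthalimide and camphorsulfonic acid (CH2Cl2, −20 °C) closes the pyran 6-exo to the selenide F6 (both C3 configurations). H2O2 and pyridine give the selenoxide F7, which undergoes syn-elimination away from oxygen to the (E)-propenyl ethers. The desired 19 is separated by chromatography from its C3 epimer F8, and the route is rejoined at 19.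

## Further compounds

F1 | step 4 | 2-hydroxy-2-methylcyclopentane-1,3-dione | CC1(O)C(=O)CCC1=O
F2 | step 4 | 2,4-dimethoxy-6-methylbenzoyl chloride | COc1cc(C)c(C(Cl)=O)c(OC)c1
F3 | step 8 | (1S,5S)-5-acetoxy-1-methyl-3-[(E)-pent-2-en-1-yl]-2-(trimethylsilyloxy)cyclopent-2-en-1-yl 2,4-dimethoxy-6-methylbenzoate | C[Si](C)(C)OC=1[C@@](C)(OC(=O)c2c(C)cc(OC)cc2OC)[C@@H](OC(C)=O)CC=1C/C=C/CC
F4 | step 8 | (2S,3S)-3-acetoxy-2-methyl-5-[(E)-pent-2-en-1-yl]-1-(trimethylsilyloxy)bicyclo[3.1.0]hexan-2-yl 2,4-dimethoxy-6-methylbenzoate | C[Si](C)(C)OC12[C@@](C)(OC(=O)c3c(C)cc(OC)cc3OC)[C@@H](OC(C)=O)CC1(C/C=C/CC)C2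
F5 | step 8 | (1S,2S)-2-acetoxy-4-chloro-1-methyl-6-oxo-4-[(E)-pent-2-en-1-yl]cyclohexyl 2,4-dimethoxy-6-methylbenzoate | O=C1[C@@](C)(OC(=O)c2c(C)cc(OC)cc2OC)[C@@H](OC(C)=O)CC(Cl)(C/C=C/CC)C1
F6 | step 12 | (6S,7S)-6-acetoxy-7-methyl-8-oxo-3-[1-(phenylselanyl)propyl]-3,4,5,6,7,8-hexahydro-1H-isochromen-7-yl 2,4-dimethoxy-6-methylbenzoate (C3 epimers) | CCC([Se]c1ccccc1)C1CC2=C(CO1)C(=O)[C@@](C)(OC(=O)c1c(C)cc(OC)cc1OC)[C@@H](OC(C)=O)C2
F7 | step 12 | selenoxide of F6 | CCC([Se](=O)c1ccccc1)C1CC2=C(CO1)C(=O)[C@@](C)(OC(=O)c1c(C)cc(OC)cc1OC)[C@@H](OC(C)=O)C2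
F8 | step 12 | (3R,6S,7S)-6-acetoxy-7-methyl-8-oxo-3-[(E)-prop-1-en-1-yl]-3,4,5,6,7,8-hexahydro-1H-isochromen-7-yl 2,4-dimethoxy-6-methylbenzoate (C3 epimer of 19) | C/C=C/[C@H]1CC2=C(CO1)C(=O)[C@@](C)(OC(=O)c1c(C)cc(OC)cc1OC)[C@@H](OC(C)=O)C2
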